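**Plan**

- Locants used: C1 ketone carbon, C2 bridgehead CH, C3=C4(CH3) etheno bridge, C5 quaternary bridgehead, C6 (O–CH), C7, C8, C9, C10 (quaternary, CH3), C11 (CH–CH3), C12 lactone C=O; C1' (CH2) and C2' (CH carrying the 6-methylhepta-1,5-dien-2-yl group) form the ethano bridge.
- Retrosynthesis: the C1 ketone is traced to CH–CHO; the cyclohexene ring C5–C4=C3–C2–C1–C10 inside the bicyclo[2.2.2]octene is then a Diels–Alder retron with C1 and C10 as dienophile carbons. Because C10 is tied to C5 by the chain C9–C8–C7–C6, cutting C2–C1 and C5–C10 together removes the bicycle, the cyclohexane ring and both vicinal quaternary carbons, leaving a cyclohexa-1,3-diene with a tethered enal.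
- Further cuts: C7–C8 (conjugate addition to a butenolide), C11–CH3 (enolate methylation), C6–C7 and C12–O (alkynylation of a dienal, lactonisation), C5–C6 (formyl group on a dienyl triflate), and the side chain on (S)-carvone (allyl coupling, cross-metathesis).
- Forward: (S)-carvone → chain-extended enone → dienyl triflate → dienal → butenolide → all-trans lactone carrying the enal → intramolecular cycloaddition (cyclohexane ring and bicyclo[2.2.2]octene formed together) → oxidative deformylation to the C1 ketone.
- Stereochemistry: C2' from (S)-carvone; C6 from a ligand-controlled alkynylation; C7 and C11 by anti 1,2-induction on the lactone; C5, C2 and C10 in the cycloaddition, directed by C6 (allylic strain), by C2' (anti approach) and by the exo tether.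

Key step: step 15

Assumption: (S,S)-ProPhenol/Me2Zn is taken to deliver the (4S)-carbinol 7 with this dienal; if the sense of induction is the opposite, the (R,R)-ligand is used and nothing else changes.

**Route**

Step 1
Reactants: 1 (S)-carvone
Product: 2 (5S)-5-(3-chloroprop-1-en-2-yl)-2-methylcyclohex-2-en-1-one
Conditions: Ca(OCl)2, CO2 (dry ice), CH2Cl2/H2O, 0 °C
Reagents that add atoms: calcium hypochlorite, [Ca+2].[O-]Cl.[O-]Cl
Why: Ene-type chlorination by HOCl should occur at the electron-richer 1,1-disubstituted alkene (the enone alkene is deactivated) with loss of a methyl proton, giving the transposed allylic chloride and leaving the C5 stereocentre untouched.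

Step 2
Reactants: 2 (5S)-5-(3-chloroprop-1-en-2-yl)-2-methylcyclohex-2-en-1-one
Product: 3 (5S)-5-(hexa-1,5-dien-2-yl)-2-methylcyclohex-2-en-1-one
Conditions: allylB(pin), Pd2(dba)3 (cat.), PPh3, CsF, THF, 50 °C
Reagents that add atoms: allylboronic acid pinacol ester, C=CCB1OC(C)(C)C(C)(C)O1
Why: Palladium-catalysed allyl–allyl cross-coupling of Suzuki–Miyaura type should give the 1,5-diene; both allyl partners have equivalent termini, so no regiochemical question arises, and the allylboronate should not add to the enone.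

Step 3
Reactants: 3 (5S)-5-(hexa-1,5-dien-2-yl)-2-methylcyclohex-2-en-1-one
Product: 4 (5S)-2-methyl-5-(6-methylhepta-1,5-dien-2-yl)cyclohex-2-en-1-one
Conditions: second-generation Grubbs catalyst (cat.), 2-methyl-2-butene (excess), CH2Cl2, 40 °C
Reagents that add atoms: 2-methylbut-2-ene, CC=C(C)C
Why: Olefin cross-metathesis should convert only the monosubstituted alkene into the isopropylidene terminus, because the 1,1-disubstituted alkene and the enone alkene are too hindered or too electron-poor to engage.

Step 4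
Reactants: 4 (5S)-2-methyl-5-(6-methylhepta-1,5-dien-2-yl)cyclohex-2-en-1-one
Product: 5 (5R)-2-methyl-5-(6-methylhepta-1,5-dien-2-yl)cyclohexa-1,3-dien-1-yl trifluoromethanesulfonate
Conditions: Tf2O, 2,6-di-tert-butyl-4-methylpyridine, CH2Cl2, 0 °C to rt
Reagents that add atoms: trifluoromethanesulfonic anhydride, O=S(=O)(OS(=O)(=O)C(F)(F)F)C(F)(F)F
Why: O-Triflation of the enone followed by loss of the γ-proton at C4 under buffered conditions should give the linearly conjugated dienyl triflate, as with steroidal 4-en-3-ones; C5 is not deprotonated and keeps its configuration (the descriptor becomes R only through the priority rules).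

Step 5
Reactants: 5 (5R)-2-methyl-5-(6-methylhepta-1,5-dien-2-yl)cyclohexa-1,3-dien-1-yl trifluoromethanesulfonate
Product: 6 (5R)-2-methyl-5-(6-methylhepta-1,5-dien-2-yl)cyclohexa-1,3-diene-1-carbaldehyde
Conditions: CO (1 atm), Pd(OAc)2 (cat.), dppp, Et3SiH, Et3N, DMF, 70 °C
Reagents that add atoms: carbon monoxide, [C-]#[O+]
Why: Palladium-catalysed reductive carbonylation of the alkenyl triflate (oxidative addition, CO insertion, hydride transfer from the silane) should give the dienal without touching the isolated alkenes.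

Step 6
Reactants: 6 (5R)-2-methyl-5-(6-methylhepta-1,5-dien-2-yl)cyclohexa-1,3-diene-1-carbaldehyde
Product: 7 methyl (4S)-4-hydroxy-4-[(5R)-2-methyl-5-(6-methylhepta-1,5-dien-2-yl)cyclohexa-1,3-dien-1-yl]but-2-ynoate
Conditions: methyl propiolate, Me2Zn, (S,S)-ProPhenol (cat.), Ph3PO (cat.), PhMe, 4 °C
Reagents that add atoms: methyl propiolate, C#CC(=O)OC
Why: Zinc–ProPhenol-catalysed enantioselective addition of the zinc alkynylide to the unsaturated aldehyde should set C6 under ligand control, independently of the remote ring stereocentre, and the weakly basic zinc reagent should spare the vinylogously acidic ring C–H.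

Step 7
Reactants: 7 methyl (4S)-4-hydroxy-4-[(5R)-2-methyl-5-(6-methylhepta-1,5-dien-2-yl)cyclohexa-1,3-dien-1-yl]but-2-ynoate
Product: 9 (5S)-5-[(5R)-2-methyl-5-(6-methylhepta-1,5-dien-2-yl)cyclohexa-1,3-dien-1-yl]furan-2(5H)-one, via (Z)-hydroxy enoate 8 (not isolated)
Conditions: H2 (1 atm), Pd/CaCO3 poisoned with Pb(OAc)2, quinoline, EtOAc, rt; then PhMe, 40 °C
Reagents that add atoms: none
Why: Semihydrogenation of the ynoate on the poisoned catalyst, which reduces the alkyne ahead of the alkenes, should give the (Z)-γ-hydroxy enoate, and this should lactonise to the butenolide without acid.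

Step 8
Reactants: 10 4-bromobut-1-yne
Product: 12 ethyl (2E)-5-bromo-3-methylpent-2-enoate, via alkenylalane 11 (not isolated)
Conditions: Me3Al, Cp2ZrCl2 (cat.), CH2Cl2, 0 °C to rt; then ClCO2Et, 0 °C
Reagents that add atoms: trimethylaluminium, C[Al](C)C; ethyl chloroformate, CCOC(=O)Cl
Why: Zirconium-catalysed syn-carboalumination of the terminal alkyne places methyl on the internal carbon, and acylation of the neutral alkenylalane with retention should give the (E)-enoate; no ate complex is formed, so the bromide should not be displaced.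

Step 9
Reactants: 12 ethyl (2E)-5-bromo-3-methylpent-2-enoate
Product: 13 (2E)-5-bromo-3-methylpent-2-en-1-ol
Conditions: i-Bu2AlH, CH2Cl2, −78 °C
Reagents that add atoms: none
Why: 1,2-Reduction of the conjugated ester by the aluminium hydride at low temperature should give the allylic alcohol and leave the primary bromide and the alkene geometry intact.

Step 10
Reactants: 13 (2E)-5-bromo-3-methylpent-2-en-1-ol
Product: 14 {[(2E)-5-bromo-3-methylpent-2-en-1-yl]oxy}(tert-butyl)dimethylsilane
Conditions: TBSCl, imidazole, CH2Cl2, rt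
Reagents that add atoms: tert-butyldimethylsilyl chloride, CC(C)(C)[Si](C)(C)Cl
Why: Routine silylation of the primary allylic alcohol masks it for the organometallic steps.

Step 11
Reactants: 9 (5S)-5-[(5R)-2-methyl-5-(6-methylhepta-1,5-dien-2-yl)cyclohexa-1,3-dien-1-yl]furan-2(5H)-one; 14 {[(2E)-5-bromo-3-methylpent-2-en-1-yl]oxy}(tert-butyl)dimethylsilane
Product: 17 (4S,5S)-4-[(3E)-5-(tert-butyldimethylsilyloxy)-3-methylpent-3-en-1-yl]-5-[(5R)-2-methyl-5-(6-methylhepta-1,5-dien-2-yl)cyclohexa-1,3-dien-1-yl]oxolan-2-one, via Grignard reagent 15 (not isolated), via silyl ketene acetal 16 (not isolated)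
Conditions: Mg, THF, rt; then CuBr·SMe2 (cat.), TMSCl, 9, THF, −78 °C; aq. NH4Cl
Reagents that add atoms: none
Why: Copper-catalysed, TMSCl-accelerated conjugate addition of the Grignard reagent to the 5-substituted butenolide should occur anti to the dienyl group on C6 and so set C7 trans to it, while silyl trapping of the enolate should suppress proton transfer from the acidic γ-position.

Step 12
Reactants: 17 (4S,5S)-4-[(3E)-5-(tert-butyldimethylsilyloxy)-3-methylpent-3-en-1-yl]-5-[(5R)-2-methyl-5-(6-methylhepta-1,5-dien-2-yl)cyclohexa-1,3-dien-1-yl]oxolan-2-one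
Product: 19 (3S,4S,5S)-4-[(3E)-5-(tert-butyldimethylsilyloxy)-3-methylpent-3-en-1-yl]-3-methyl-5-[(5R)-2-methyl-5-(6-methylhepta-1,5-dien-2-yl)cyclohexa-1,3-dien-1-yl]oxolan-2-one, via lithium enolate 18 (not isolated)
Conditions: LiN(i-Pr)2, THF, −78 °C; then MeI, −78 to −40 °C
Reagents that add atoms: iodomethane, CI
Why: Kinetic alkylation of the lactone enolate should take place anti to the adjacent C7 substituent, giving the all-trans 3-methyl lactone (also the thermodynamically preferred epimer) and so setting C11.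

Step 13
Reactants: 19 (3S,4S,5S)-4-[(3E)-5-(tert-butyldimethylsilyloxy)-3-methylpent-3-en-1-yl]-3-methyl-5-[(5R)-2-methyl-5-(6-methylhepta-1,5-dien-2-yl)cyclohexa-1,3-dien-1-yl]oxolan-2-one
Product: 20 (3S,4S,5S)-4-[(3E)-5-hydroxy-3-methylpent-3-en-1-yl]-3-methyl-5-[(5R)-2-methyl-5-(6-methylhepta-1,5-dien-2-yl)cyclohexa-1,3-dien-1-yl]oxolan-2-one
Conditions: Bu4NF, AcOH, THF, 0 °C to rt
Reagents that add atoms: none
Why: Buffered fluoride should cleave the primary silyl ether while the acid-sensitive dienylic lactone C–O bond and the epimerisable centres are left alone.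

Step 14
Reactants: 20 (3S,4S,5S)-4-[(3E)-5-hydroxy-3-methylpent-3-en-1-yl]-3-methyl-5-[(5R)-2-methyl-5-(6-methylhepta-1,5-dien-2-yl)cyclohexa-1,3-dien-1-yl]oxolan-2-one
Product: 21 (2E)-3-methyl-5-{(2S,3S,4S)-4-methyl-2-[(5R)-2-methyl-5-(6-methylhepta-1,5-dien-2-yl)cyclohexa-1,3-dien-1-yl]-5-oxooxolan-3-yl}pent-2-enal
Conditions: MnO2, CH2Cl2, rt
Reagents that add atoms: none
Why: MnO2 oxidises only the allylic alcohol and should give the (E)-enal under neutral conditions without isomerising the diene.

Step 15
Reactants: 21 (2E)-3-methyl-5-{(2S,3S,4S)-4-methyl-2-[(5R)-2-methyl-5-(6-methylhepta-1,5-dien-2-yl)cyclohexa-1,3-dien-1-yl]-5-oxooxolan-3-yl}pent-2-enal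
Product: 22 formyl cycloadduct (the target skeleton with C1 as CH–CHO, formyl syn to the C3=C4 bridge)
Conditions: PhMe (0.01 M), BHT (cat.), 150 °C, sealed tube, degassed
Reagents that add atoms: none
Why: A thermal, suprafacial [4+2] cycloaddition between the ring diene C5=C4–C3=C2 and the tethered enal C10=C1 forms C5–C10 and C2–C1 in one event, so the two adjacent quaternary carbons, the bicyclo[2.2.2]octene and the cyclohexane ring arise together; the closest known reaction type is the type 1 intramolecular Diels–Alder reaction of 1-tethered cyclohexa-1,3-dienes used for bicyclo[2.2.2]octene terpenoids. The cyclohexane ring (C5–C6–C7–C8–C9–C10) closes in the fused mode through a chair-like six-membered tether ring, and the second ring results from bridging the 1,4-positions (C5 and C2) of the diene ring by the C10–C1 unit. The diene face is chosen by C6, since allylic 1,3-strain with the C4 methyl should place the C6 hydrogen in the diene plane, the C6–O bond on the rear face and the C7 chain on the front face, which is also the face anti to the C2' side chain, so both controllers act in the same sense and fix C5 and C2. C10 follows from the exo position of the tether (C10 methyl endo, over C4=C3), the only arrangement in which the trans-lactone chain does not pass over the C4 methyl; the formyl-bearing C1 is set endo by the E-alkene but is erased in step 16. The step needs periselectivity for the conjugated diene over the three isolated alkenes, which the tether geometry and the electron-poor enal should provide, and freedom from hydrogen shifts of the diene, which a temperature well below 200 °C with exclusion of acid and oxygen should secure.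

Step 16
Reactants: 22 formyl cycloadduct
Product: 23 target CNP0385704.3
Conditions: O2 (1 atm), Cu(OAc)2 (cat.), 2,2'-bipyridine, DABCO, DMF, 40 °C
Reagents that add atoms: dioxygen, O=O
Why: Copper-catalysed aerobic oxidative deformylation of the α-branched aldehyde (enolisation, oxygenation at C1, loss of formate) should convert the CH–CHO unit into the C1 ketone and erase the C1 stereocentre, the lactone and the alkenes being inert to these conditions.

**Compound list**

1 | (S)-carvone, (5S)-2-methyl-5-(prop-1-en-2-yl)cyclohex-2-en-1-one | CC1=CC[C@@H](CC1=O)C(C)=C | starting material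
2 | (5S)-5-(3-chloroprop-1-en-2-yl)-2-methylcyclohex-2-en-1-one | CC1=CC[C@@H](CC1=O)C(CCl)=C | intermediate
3 | (5S)-5-(hexa-1,5-dien-2-yl)-2-methylcyclohex-2-en-1-one | CC1=CC[C@@H](CC1=O)C(CCC=C)=C | intermediate
4 | (5S)-2-methyl-5-(6-methylhepta-1,5-dien-2-yl)cyclohex-2-en-1-one | CC1=CC[C@@H](CC1=O)C(CCC=C(C)C)=C | intermediate
5 | (5R)-2-methyl-5-(6-methylhepta-1,5-dien-2-yl)cyclohexa-1,3-dien-1-yl trifluoromethanesulfonate | CC1=C(OS(=O)(=O)C(F)(F)F)C[C@@H](C(CCC=C(C)C)=C)C=C1 | intermediate
6 | (5R)-2-methyl-5-(6-methylhepta-1,5-dien-2-yl)cyclohexa-1,3-diene-1-carbaldehyde | CC1=C(C=O)C[C@@H](C(CCC=C(C)C)=C)C=C1 | intermediate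
7 | methyl (4S)-4-hydroxy-4-[(5R)-2-methyl-5-(6-methylhepta-1,5-dien-2-yl)cyclohexa-1,3-dien-1-yl]but-2-ynoate | COC(=O)C#C[C@H](O)C1=C(C)C=C[C@@H](C1)C(CCC=C(C)C)=C | intermediate
8 | methyl (2Z,4S)-4-hydroxy-4-[(5R)-2-methyl-5-(6-methylhepta-1,5-dien-2-yl)cyclohexa-1,3-dien-1-yl]but-2-enoate | COC(=O)/C=C\[C@H](O)C1=C(C)C=C[C@@H](C1)C(CCC=C(C)C)=C | intermediate
9 | (5S)-5-[(5R)-2-methyl-5-(6-methylhepta-1,5-dien-2-yl)cyclohexa-1,3-dien-1-yl]furan-2(5H)-one | O=C1O[C@@H](C=C1)C2=C(C)C=C[C@@H](C2)C(CCC=C(C)C)=C | intermediate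
10 | 4-bromobut-1-yne | C#CCCBr | starting material
11 | [(1E)-4-bromo-2-methylbut-1-en-1-yl]dimethylalane | C[Al](C)/C=C(\C)CCBr | intermediate
12 | ethyl (2E)-5-bromo-3-methylpent-2-enoate | CCOC(=O)/C=C(\C)CCBr | intermediate
13 | (2E)-5-bromo-3-methylpent-2-en-1-ol | OC/C=C(\C)CCBr | intermediate
14 | {[(2E)-5-bromo-3-methylpent-2-en-1-yl]oxy}(tert-butyl)dimethylsilane | CC(C)(C)[Si](C)(C)OC/C=C(\C)CCBr | intermediate
15 | bromo[(3E)-5-(tert-butyldimethylsilyloxy)-3-methylpent-3-en-1-yl]magnesium | Br[Mg]CC/C(C)=C/CO[Si](C)(C)C(C)(C)C | intermediate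
16 | trimethylsilyl ketene acetal of 17 (2-trimethylsilyloxy-4,5-dihydrofuran; C4 and C5 as in 17) | C[Si](C)(C)OC1=C[C@H](CC/C(C)=C/CO[Si](C)(C)C(C)(C)C)[C@H](O1)C2=C(C)C=C[C@@H](C2)C(CCC=C(C)C)=C | intermediate
17 | (4S,5S)-4-[(3E)-5-(tert-butyldimethylsilyloxy)-3-methylpent-3-en-1-yl]-5-[(5R)-2-methyl-5-(6-methylhepta-1,5-dien-2-yl)cyclohexa-1,3-dien-1-yl]oxolan-2-one | O=C1C[C@H](CC/C(C)=C/CO[Si](C)(C)C(C)(C)C)[C@H](O1)C2=C(C)C=C[C@@H](C2)C(CCC=C(C)C)=C | intermediate
18 | lithium enolate of 17 (C4 and C5 as in 17) | [Li]OC1=C[C@H](CC/C(C)=C/CO[Si](C)(C)C(C)(C)C)[C@H](O1)C2=C(C)C=C[C@@H](C2)C(CCC=C(C)C)=C | intermediate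
19 | (3S,4S,5S)-4-[(3E)-5-(tert-butyldimethylsilyloxy)-3-methylpent-3-en-1-yl]-3-methyl-5-[(5R)-2-methyl-5-(6-methylhepta-1,5-dien-2-yl)cyclohexa-1,3-dien-1-yl]oxolan-2-one | O=C1[C@@H](C)[C@H](CC/C(C)=C/CO[Si](C)(C)C(C)(C)C)[C@H](O1)C2=C(C)C=C[C@@H](C2)C(CCC=C(C)C)=C | intermediate
20 | (3S,4S,5S)-4-[(3E)-5-hydroxy-3-methylpent-3-en-1-yl]-3-methyl-5-[(5R)-2-methyl-5-(6-methylhepta-1,5-dien-2-yl)cyclohexa-1,3-dien-1-yl]oxolan-2-one | O=C1[C@@H](C)[C@H](CC/C(C)=C/CO)[C@H](O1)C2=C(C)C=C[C@@H](C2)C(CCC=C(C)C)=C | intermediate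
21 | (2E)-3-methyl-5-{(2S,3S,4S)-4-methyl-2-[(5R)-2-methyl-5-(6-methylhepta-1,5-dien-2-yl)cyclohexa-1,3-dien-1-yl]-5-oxooxolan-3-yl}pent-2-enal | O=C1[C@@H](C)[C@H](CC/C(C)=C/C=O)[C@H](O1)C2=C(C)C=C[C@@H](C2)C(CCC=C(C)C)=C | intermediate
22 | formyl cycloadduct: target skeleton with C1 as CH–CHO, formyl syn to the C3=C4 bridge, all other centres as in 23 | C=C(CCC=C(C)C)[C@@H]1C[C@]23C(C)=C[C@H]1[C@@H](C=O)[C@]2(C)CC[C@H]1[C@H](C)C(=O)O[C@@H]13 | intermediate
23 | CNP0385704.3: bicyclo[2.2.2]oct-5-en-2-one (C1 ketone, C3=C4 bridge, C1'–C2' bridge) fused at C5–C10 to a cyclohexane carrying a trans-fused α-methyl-γ-lactone; C10 methyl and the C2' dienyl chain both syn to the C3=C4 bridge, 6-O and C11 equatorial, 11-methyl cis to H-7 | C=C(CCC=C(C)C)[C@@H]1C[C@]23C(C)=C[C@H]1C(=O)[C@]2(C)CC[C@H]1[C@H](C)C(=O)O[C@@H]13 | target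

**Step count and risks**

Total steps: 16. Longest linear sequence: 13 (steps 1–7 and 11–16); steps 8–10 make the side-chain bromide.

Steps most likely to fail:

Step 15. The forming C5–C10 bond joins two fully substituted carbons, so cycloaddition may be slower than hydrogen shift or oligomerisation of the diene. The fallback changes the dienophile from a neutral enal to an allyl cation. It sets out from enal 21, which is converted with 1,2-bis(trimethylsilyloxy)ethane and catalytic TMSOTf at −78 °C into the 2-alkenyl-1,3-dioxolane F1. Further exposure to catalytic TMSOTf or TfOH at −78 °C should ionise the acetal to a dioxolanylium-stabilised allyl cation, and the stepwise ionic Diels–Alder reaction, which tolerates congestion better than the concerted one, should give the cycloadduct acetal F2. Mild hydrolysis (PPTS, acetone/H2O) then comes back to the route at aldehyde 22; either C1 epimer serves, since step 16 erases that centre.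

Step 16. Enolisation of the hindered aldehyde (flanked by a quaternary carbon and a bridgehead) may be too slow, or allylic autoxidation may compete. The fallback removes the extra carbon as CO2 instead of formate. It sets out from 22: Pinnick oxidation (NaClO2, NaH2PO4, 2-methyl-2-butene, t-BuOH/H2O) should give the carboxylic acid F3, and photochemical decarboxylative oxygenation (CeCl3 (cat.), O2, blue light, MeCN) should convert it by way of the C1 radical into ketone 23, where it rejoins the route.

Step 4. Deprotonation at C6 instead of C4 would give the cross-conjugated triflate, and acid could trigger aromatisation. The fallback reaches the dienal without an enol triflate. It sets out from enone 4: Wittig reaction with Ph3P=CHOMe (from (methoxymethyl)triphenylphosphonium chloride and KN(SiMe3)2, THF, 0 °C) should give the 1-(methoxymethylidene)cyclohex-2-ene F4. Dehydrogenation of this dienol ether with DDQ (1 equiv, wet CH2Cl2, 0 °C), by hydride abstraction from C4 and hydrolysis of the oxocarbenium ion, should give dienal 6, where it rejoins the route and makes step 5 unnecessary.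

Further compounds
F1 | step 15 | (3S,4S,5S)-4-[(3E)-4-(1,3-dioxolan-2-yl)-3-methylbut-3-en-1-yl]-3-methyl-5-[(5R)-2-methyl-5-(6-methylhepta-1,5-dien-2-yl)cyclohexa-1,3-dien-1-yl]oxolan-2-one | O=C1[C@@H](C)[C@H](CC/C(C)=C/C3OCCO3)[C@H](O1)C2=C(C)C=C[C@@H](C2)C(CCC=C(C)C)=C
F2 | step 15 | 1,3-dioxolane acetal of cycloadduct 22 | C=C(CCC=C(C)C)[C@@H]1C[C@]23C(C)=C[C@H]1[C@@H](C4OCCO4)[C@]2(C)CC[C@H]1[C@H](C)C(=O)O[C@@H]13
F3 | step 16 | carboxylic acid corresponding to 22 (C1–CO2H) | C=C(CCC=C(C)C)[C@@H]1C[C@]23C(C)=C[C@H]1[C@@H](C(=O)O)[C@]2(C)CC[C@H]1[C@H](C)C(=O)O[C@@H]13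
F4 | step 4 | (5S)-1-(methoxymethylidene)-2-methyl-5-(6-methylhepta-1,5-dien-2-yl)cyclohex-2-ene (enol ether geometry not controlled) | COC=C1C(C)=CC[C@@H](C1)C(CCC=C(C)C)=C
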